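**Retrosynthetic overview**

1. Feature: ring A is a phloroglucinol with hydroxyls on C2, C4 and C6 and the ether oxygen to ring B on C1. It is the enolised ring form of a 6-aryloxy-3,5-dioxohexanoate chain. Ring A is disconnected at C1–C2 (chain C6 to ester C1) by a Claisen cyclisation and is the only ring that is built, last (22 ⇐ 21 ⇐ 19).
2. The chain is carried as its 3-O-methyl enol ether 19. In a free 3,5-dioxo ester, strong base would deprotonate C2 first and turn the ester into an inert enolate, and O-lactonisation would end in a 4-hydroxypyranone; the enol ether removes both problems.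
3. 19 ⇐ Weinreb amide 15 + lithium dienolate of methyl (E)-3-methoxybut-2-enoate 16. 15 ⇐ BCD phenol 13 by SN2, so the crowded ring A–O–ring B ether is made as a simple alkyl aryl ether.
4. 13 ⇐ two rounds of Ullmann etherification then Dakin oxidation on a 2,4,6-trimethoxyresorcinol core for ring C, whose second phenol is masked as an aldehyde (5). Ring D iodide 6 goes on first, ring B bromoaldehyde 10 second; rings B, C and D are bought as benzenes.
5. The nine methyl ethers are cleaved in the last step.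

Key step: step 9

Remark: the target has no stereocentre and its diaryl ether axes rotate freely, so it is achiral and no stereocontrol is needed. The ring A oxygen that comes from chain C3 stays a methyl ether until the final demethylation. ArBCD below means 3,4-dimethoxy-5-[2,4,6-trimethoxy-3-(3,4,5-trimethoxyphenoxy)phenoxy]phenyl.

**Route**

Step 1
Reactants: 1 2,4,6-trimethoxybenzaldehyde
Product: 3 2,4,6-trimethoxyphenol, via 2,4,6-trimethoxyphenyl formate 2 (not isolated)
Conditions: mCPBA, CH2Cl2, 0 °C to rt; aq. Na2S2O3 wash; then K2CO3 (cat.), MeOH, rt, Ar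
Reagents that add atoms: mCPBA, OOC(=O)c1cccc(Cl)c1
Why: Dakin-type Baeyer–Villiger oxidation, in which the electron-rich aryl group migrates to oxygen and the formate shields the new phenol from the peracid until methanolysis.

Step 2
Reactants: 3 2,4,6-trimethoxyphenol
Product: 5 3-hydroxy-2,4,6-trimethoxybenzaldehyde, via aryl iminium chloride 4 (not isolated)
Conditions: POCl3, DMF, 0 °C to rt; then H2O, 50 °C
Reagents that add atoms: N,N-dimethylformamide, CN(C)C=O; water, O
Why: Vilsmeier–Haack formylation at the only type of ring C–H, which lies ortho, ortho and para to the three methoxy groups; one formyl group deactivates the ring against a second, and any O-formyl group on the phenol is lost in the hydrolysis.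

Step 3
Reactants: 5 3-hydroxy-2,4,6-trimethoxybenzaldehyde; 6 5-iodo-1,2,3-trimethoxybenzene
Product: 7 2,4,6-trimethoxy-3-(3,4,5-trimethoxyphenoxy)benzaldehyde
Conditions: CuI (10 mol%), picolinic acid (20 mol%), K3PO4, DMSO, 90 °C, Ar
Reagents that add atoms: none
Why: Ullmann diaryl ether synthesis with a copper/picolinate catalyst suited to 2,6-disubstituted phenols and an unhindered aryl iodide; the non-enolisable aldehyde is a spectator and keeps the second ring C oxygen masked.

Step 4
Reactants: 7 2,4,6-trimethoxy-3-(3,4,5-trimethoxyphenoxy)benzaldehyde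
Product: 9 2,4,6-trimethoxy-3-(3,4,5-trimethoxyphenoxy)phenol, via CD aryl formate 8 (not isolated)
Conditions: mCPBA, CH2Cl2, 0 °C to rt; aq. Na2S2O3 wash; then K2CO3 (cat.), MeOH, rt, Ar
Reagents that add atoms: mCPBA, OOC(=O)c1cccc(Cl)c1
Why: Dakin-type Baeyer–Villiger oxidation of a benzaldehyde with two ortho and one para alkoxy group, where aryl migration should be fast compared with oxidation of the other ring.

Step 5
Reactants: 9 2,4,6-trimethoxy-3-(3,4,5-trimethoxyphenoxy)phenol; 10 3-bromo-4,5-dimethoxybenzaldehyde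
Product: 11 3,4-dimethoxy-5-[2,4,6-trimethoxy-3-(3,4,5-trimethoxyphenoxy)phenoxy]benzaldehyde
Conditions: CuI (20 mol%), picolinic acid (40 mol%), K3PO4, DMSO, 100 °C, Ar
Reagents that add atoms: none
Why: Second Ullmann etherification of the only free phenol with an aryl bromide carrying one ortho methoxy group; the formyl group marks the future ring B oxygen.

Step 6
Reactants: 11 3,4-dimethoxy-5-[2,4,6-trimethoxy-3-(3,4,5-trimethoxyphenoxy)phenoxy]benzaldehyde
Product: 13 3,4-dimethoxy-5-[2,4,6-trimethoxy-3-(3,4,5-trimethoxyphenoxy)phenoxy]phenol (ArBCD–OH), via BCD aryl formate 12 (not isolated)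
Conditions: mCPBA, CH2Cl2, 0 °C to rt; aq. Na2S2O3 wash; then K2CO3 (cat.), MeOH, rt, Ar
Reagents that add atoms: mCPBA, OOC(=O)c1cccc(Cl)c1
Why: Baeyer–Villiger oxidation of a 3,4,5-trioxygenated benzaldehyde, whose para alkoxy group favours aryl over hydride migration, followed by formate methanolysis.

Step 7
Reactants: 13 ArBCD–OH; 14 2-chloro-N-methoxy-N-methylacetamide
Product: 15 2-(ArBCD-oxy)-N-methoxy-N-methylacetamide
Conditions: K2CO3, NaI (cat.), DMF, 60 °C, Ar
Reagents that add atoms: none
Why: Williamson ether synthesis (SN2 on an α-halo amide with Finkelstein assistance) at the single, unhindered phenol.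

Step 8
Reactants: 15 2-(ArBCD-oxy)-N-methoxy-N-methylacetamide; 16 methyl (2E)-3-methoxybut-2-enoate
Product: 19 methyl (2E)-6-(ArBCD-oxy)-3-methoxy-5-oxohex-2-enoate, via lithium dienolate 17 (not isolated), via lithium hemiaminal adduct 18 (not isolated)
Conditions: 16, LDA, THF, −78 °C; then 15, −78 to −40 °C; aq. NH4Cl
Reagents that add atoms: none
Why: γ-Acylation of the lithium dienolate of a β-alkoxy enoate by a Weinreb amide, whose chelated tetrahedral adduct survives until quench so that neither over-addition nor proton transfer from the acidic product occurs; the ester stays cis to C4 (2E).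

Step 9
Reactants: 19 methyl (2E)-6-(ArBCD-oxy)-3-methoxy-5-oxohex-2-enoate
Product: 21 2-(ArBCD-oxy)-5-methoxybenzene-1,3-diol, via cyclohexenedione keto tautomer 20 (not isolated)
Conditions: NaOMe (5 equiv), MeOH, 65 °C then 110 °C (sealed tube), Ar; then aq. HCl
Reagents that add atoms: none
Why: Proposed new method: methoxide reversibly forms the C6 enolate of 19 (the α-aryloxy ketone position), which adds to the C1 ester carbonyl, methoxide leaves and the cyclohexenedione 20 enolises to the aromatic diol; the closest known reaction type is the alkoxide-induced Claisen recyclisation of 4-methoxy-6-methyl-2-pyranone, through ring-opened methyl 3-methoxy-5-oxohex-2-enoate, to 5-methoxyresorcinol, and an aryloxy-bearing nucleophilic carbon has not been shown in it. Ring A closes in a 6-(enolendo)-exo-trig mode, forming its C1–C2 bond (chain C6 to C1). No stereocentre results, since the sp3 carbon of 20 is lost on enolisation. The step needs C-acylation to win over O-acylation and over enolisation of the ester: C2 is vinylic in the enol ether, so the ester cannot be masked as an enolate, and lactonisation through O5 gives only a 4-methoxy-2-pyranone that methoxide reopens, whereas C-acylation ends in an aromatic phenoxide and is irreversible. The (2E) geometry holds the ester cis to C4 as the ring demands, and the aryloxy group should raise the acidity of C6 relative to the methyl case.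

Step 10
Reactants: 21 2-(ArBCD-oxy)-5-methoxybenzene-1,3-diol
Product: 22 2-{3,4-dihydroxy-5-[2,4,6-trihydroxy-3-(3,4,5-trihydroxyphenoxy)phenoxy]phenoxy}benzene-1,3,5-triol (CNP0214481.0)
Conditions: BBr3 (excess), CH2Cl2, −78 °C to rt; then MeOH/H2O, 0 °C, Ar
Reagents that add atoms: none
Why: Lewis-acid demethylation (boron complexation, then bromide SN2 at methyl) should cleave all nine aryl methyl ethers while the diaryl ether bonds stay intact; work-up under argon guards the pyrogallol-type rings against air oxidation.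

**Compound list**

1 | 2,4,6-trimethoxybenzaldehyde | COc1cc(OC)c(C=O)c(OC)c1 | starting material
2 | 2,4,6-trimethoxyphenyl formate | COc1cc(OC)c(OC=O)c(OC)c1 | intermediate (not isolated)
3 | 2,4,6-trimethoxyphenol | COc1cc(OC)c(O)c(OC)c1 | intermediate
4 | N-[(3-hydroxy-2,4,6-trimethoxyphenyl)methylidene]-N-methylmethanaminium chloride | C[N+](C)=Cc1c(OC)cc(OC)c(O)c1OC.[Cl-] | intermediate (not isolated)
5 | 3-hydroxy-2,4,6-trimethoxybenzaldehyde | O=Cc1c(OC)cc(OC)c(O)c1OC | intermediate
6 | 5-iodo-1,2,3-trimethoxybenzene | COc1cc(I)cc(OC)c1OC | starting material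
7 | 2,4,6-trimethoxy-3-(3,4,5-trimethoxyphenoxy)benzaldehyde | O=Cc1c(OC)cc(OC)c(Oc2cc(OC)c(OC)c(OC)c2)c1OC | intermediate
8 | 2,4,6-trimethoxy-3-(3,4,5-trimethoxyphenoxy)phenyl formate | O=COc1c(OC)cc(OC)c(Oc2cc(OC)c(OC)c(OC)c2)c1OC | intermediate (not isolated)
9 | 2,4,6-trimethoxy-3-(3,4,5-trimethoxyphenoxy)phenol | Oc1c(OC)cc(OC)c(Oc2cc(OC)c(OC)c(OC)c2)c1OC | intermediate
10 | 3-bromo-4,5-dimethoxybenzaldehyde | O=Cc1cc(Br)c(OC)c(OC)c1 | starting material
11 | 3,4-dimethoxy-5-[2,4,6-trimethoxy-3-(3,4,5-trimethoxyphenoxy)phenoxy]benzaldehyde | O=Cc1cc(OC)c(OC)c(Oc2c(OC)cc(OC)c(Oc3cc(OC)c(OC)c(OC)c3)c2OC)c1 | intermediate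
12 | 3,4-dimethoxy-5-[2,4,6-trimethoxy-3-(3,4,5-trimethoxyphenoxy)phenoxy]phenyl formate | O=COc1cc(OC)c(OC)c(Oc2c(OC)cc(OC)c(Oc3cc(OC)c(OC)c(OC)c3)c2OC)c1 | intermediate (not isolated)
13 | 3,4-dimethoxy-5-[2,4,6-trimethoxy-3-(3,4,5-trimethoxyphenoxy)phenoxy]phenol | Oc1cc(OC)c(OC)c(Oc2c(OC)cc(OC)c(Oc3cc(OC)c(OC)c(OC)c3)c2OC)c1 | intermediate
14 | 2-chloro-N-methoxy-N-methylacetamide | CON(C)C(=O)CCl | starting material
15 | 2-{3,4-dimethoxy-5-[2,4,6-trimethoxy-3-(3,4,5-trimethoxyphenoxy)phenoxy]phenoxy}-N-methoxy-N-methylacetamide | CON(C)C(=O)COc1cc(OC)c(OC)c(Oc2c(OC)cc(OC)c(Oc3cc(OC)c(OC)c(OC)c3)c2OC)c1 | intermediate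
16 | methyl (2E)-3-methoxybut-2-enoate | COC(=O)/C=C(/OC)C | starting material
17 | lithium 1,3-dimethoxybuta-1,3-dien-1-olate | [Li+].[O-]C(OC)=CC(=C)OC | intermediate (not isolated)
18 | lithium alkoxide of the N-methoxy-N-methyl hemiaminal at C5 of 19 (racemic, transient) | [Li+].[O-]C(COc1cc(OC)c(OC)c(Oc2c(OC)cc(OC)c(Oc3cc(OC)c(OC)c(OC)c3)c2OC)c1)(C/C(OC)=C\C(=O)OC)N(C)OC | intermediate (not isolated)
19 | methyl (2E)-6-{3,4-dimethoxy-5-[2,4,6-trimethoxy-3-(3,4,5-trimethoxyphenoxy)phenoxy]phenoxy}-3-methoxy-5-oxohex-2-enoate | COC(=O)/C=C(/OC)CC(=O)COc1cc(OC)c(OC)c(Oc2c(OC)cc(OC)c(Oc3cc(OC)c(OC)c(OC)c3)c2OC)c1 | intermediate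
20 | 2-(ArBCD-oxy)-5-methoxycyclohex-4-ene-1,3-dione (racemic, transient) | COC1=CC(=O)C(Oc2cc(OC)c(OC)c(Oc3c(OC)cc(OC)c(Oc4cc(OC)c(OC)c(OC)c4)c3OC)c2)C(=O)C1 | intermediate (not isolated)
21 | 2-{3,4-dimethoxy-5-[2,4,6-trimethoxy-3-(3,4,5-trimethoxyphenoxy)phenoxy]phenoxy}-5-methoxybenzene-1,3-diol | COc1cc(O)c(Oc2cc(OC)c(OC)c(Oc3c(OC)cc(OC)c(Oc4cc(OC)c(OC)c(OC)c4)c3OC)c2)c(O)c1 | intermediate
22 | 2-{3,4-dihydroxy-5-[2,4,6-trihydroxy-3-(3,4,5-trihydroxyphenoxy)phenoxy]phenoxy}benzene-1,3,5-triol | Oc1cc(O)c(Oc2cc(O)c(O)c(Oc3c(O)cc(O)c(Oc4cc(O)c(O)c(O)c4)c3O)c2)c(O)c1 | target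

**Totals and risks**

Total step count: 10. Longest linear sequence: 10 steps (1 to 22).

Steps most likely to fail:

1. Step 9 (carries the label). C-acylation may not compete: the anion may rest as the lactonised 4-methoxy-2-pyranone or as the unreactive C4 dienolate, or methoxide may cleave the C4–C5 bond by retro-Claisen fragmentation before the ring closes. The fallback gives up the de novo ring construction and attaches ring A as a preformed arene by known chemistry. It sets out from phenol 13, which is converted with Tf2O and pyridine in CH2Cl2 into the BCD aryl triflate F1. Palladium-catalysed C–O coupling of F1 with 2,4,6-trimethoxyphenol 3 (Pd(OAc)2, tBuXPhos, K3PO4, toluene, 100 °C) should give the undecamethyl ether of the target F2. Treatment of F2 with excess BBr3 under the conditions of step 10 comes back to the route at 22.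

2. Step 8. Attack through the α-carbon of the dienolate, or proton transfer from the OCH2 group of 15 to the dienolate, would erode the γ-acylation. The fallback buys the six-carbon chain as a pyranone instead of forming the C4–C5 bond. Commercial 4-methoxy-6-methyl-2H-pyran-2-one is brominated at the methyl group (NBS, AIBN, PhCF3, reflux) to 6-(bromomethyl)-4-methoxy-2H-pyran-2-one F3. Phenol 13 is alkylated with F3 (K2CO3, acetone, 50 °C) to the 6-(ArBCD-oxymethyl)-4-methoxy-2H-pyran-2-one F4. Under the methoxide conditions of step 9 the lactone of F4 should open to 19 in the flask, so the route is rejoined at 19.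

3. Step 5. The coupling builds an ether with three ortho substituents and may be slow, so that protodebromination of 10 and base-induced loss of the aldehyde compete. The fallback replaces the copper coupling by an SNAr reaction activated by an ortho aldehyde that later becomes the ring B C4 oxygen. It sets out from phenol 9, which is heated with commercial 4-bromo-2-fluoro-6-methoxybenzaldehyde (K2CO3, DMF, 90 °C) to give 4-bromo-2-methoxy-6-(CD-aryloxy)benzaldehyde F5. Dakin oxidation (mCPBA, CH2Cl2, then K2CO3, MeOH) leads through the aryl formate F6 to the bromophenol F7. Methylation (MeI, K2CO3, DMF) gives the aryl bromide F8, and palladium-catalysed hydroxylation (Pd2(dba)3, tBuXPhos, KOH, dioxane/H2O, 100 °C) comes back to the route at 13.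

**Further compounds**

F1 | step 9 | 3,4-dimethoxy-5-[2,4,6-trimethoxy-3-(3,4,5-trimethoxyphenoxy)phenoxy]phenyl trifluoromethanesulfonate | O=S(=O)(Oc1cc(OC)c(OC)c(Oc2c(OC)cc(OC)c(Oc3cc(OC)c(OC)c(OC)c3)c2OC)c1)C(F)(F)F
F2 | step 9 | 1,2-dimethoxy-3-[2,4,6-trimethoxy-3-(3,4,5-trimethoxyphenoxy)phenoxy]-5-(2,4,6-trimethoxyphenoxy)benzene | COc1cc(OC)c(Oc2cc(OC)c(OC)c(Oc3c(OC)cc(OC)c(Oc4cc(OC)c(OC)c(OC)c4)c3OC)c2)c(OC)c1
F3 | step 8 | 6-(bromomethyl)-4-methoxy-2H-pyran-2-one | COC1=CC(=O)OC(CBr)=C1
F4 | step 8 | 6-({3,4-dimethoxy-5-[2,4,6-trimethoxy-3-(3,4,5-trimethoxyphenoxy)phenoxy]phenoxy}methyl)-4-methoxy-2H-pyran-2-one | COC1=CC(=O)OC(COc2cc(OC)c(OC)c(Oc3c(OC)cc(OC)c(Oc4cc(OC)c(OC)c(OC)c4)c3OC)c2)=C1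
F5 | step 5 | 4-bromo-2-methoxy-6-[2,4,6-trimethoxy-3-(3,4,5-trimethoxyphenoxy)phenoxy]benzaldehyde | O=Cc1c(OC)cc(Br)cc1Oc1c(OC)cc(OC)c(Oc2cc(OC)c(OC)c(OC)c2)c1OC
F6 | step 5 | 4-bromo-2-methoxy-6-[2,4,6-trimethoxy-3-(3,4,5-trimethoxyphenoxy)phenoxy]phenyl formate | O=COc1c(OC)cc(Br)cc1Oc1c(OC)cc(OC)c(Oc2cc(OC)c(OC)c(OC)c2)c1OC
F7 | step 5 | 4-bromo-2-methoxy-6-[2,4,6-trimethoxy-3-(3,4,5-trimethoxyphenoxy)phenoxy]phenol | Oc1c(OC)cc(Br)cc1Oc1c(OC)cc(OC)c(Oc2cc(OC)c(OC)c(OC)c2)c1OC
F8 | step 5 | 5-bromo-1,2-dimethoxy-3-[2,4,6-trimethoxy-3-(3,4,5-trimethoxyphenoxy)phenoxy]benzene | COc1cc(Br)cc(Oc2c(OC)cc(OC)c(Oc3cc(OC)c(OC)c(OC)c3)c2OC)c1OC
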